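## The problem

Target 25 is a 2-aryl-4H-chromen-4-one with no stereocenter, so nothing has to be set or relayed. The difficulty is the placing and the telling apart of eight oxygens. Ring A carries O1, 5-OH, 7-OH and 8-OMe around a single C–H (C6); ring B carries 2'-OH, 4'-OH and 5'-OMe; ring C carries 3-OMe. Three oxygens must end as methyl ethers and four as free phenols, so the four phenols are best carried as benzyl ethers that fall together in a neutral last step. Once O5 is free, a 5,7-dioxygenated 8-methoxyflavone can open and reclose onto the other ortho oxygen under strong acid (Wessely–Moser shift to the 6-methoxy isomer), and the free polyphenol is easily oxidised. Late acid and late oxidants are therefore to be avoided. The 2'-oxygen twists ring B out of the chromone plane and is the kind of substituent that diverts chalcone-based flavonol syntheses towards aurones. The enabling feature is that C4 is a lone carbonyl carbon between C4a of ring A and C3, while C3–C2 is a two-carbon unit bonded to ring B. Ring C can therefore be stitched from an ortho-iodophenol (O1, C8a, C4a), carbon monoxide (C4) and an aryl acetylene (C3, C2, ring B). The price is that C3 arrives as C–H and must be oxygenated after ring C exists.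

## Retrosynthesis

**Benzyl ethers last (25 from 24).** The four O–CH2Ph bonds at O5, O7, O2' and O4' are cut. Hydrogenolysis is the one deprotection that touches neither the three methyl ethers nor the isomerisation-prone ring A. Methyl ethers throughout would need selective Lewis-acid demethylation on the free 5-hydroxyflavone. Compound 24 is no simpler in skeleton, but its protecting groups survive base, butyllithium, peracid, palladium and dioxirane. The forward step must cleave four aryl benzyl ethers without reducing the tetrasubstituted C2=C3 bond.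

**The C3 oxygen (24 from 23 from 21).** The O3–CH3 bond is cut first, then the C3–O bond. The three-component assembly needs a terminal alkyne C–H, so C3 cannot arrive oxygenated and the oxygen is added to the finished chromone. Epoxidation of C2=C3 to 22 and acid isomerisation to flavonol 23 is the mildest known way, and 23 has a single free hydroxyl for methylation. The forward step must oxidise one enol-ether-like double bond beside four benzyl ethers and two electron-rich rings.

**Ring C (21 from 9, 17 and 18).** The bonds C4a–C4, C4–C3 and O1–C2 are cut, giving iodophenol 9, alkyne 17 and carbon monoxide 18. The neighbouring cuts were weighed as follows.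
- A diketone route (Baker–Venkataraman) would need a ring A acetophenone with the same regiochemical problem as 9, plus a separate acylation and an acid-mediated cyclodehydration.
- A chalcone route (Algar–Flynn–Oyamada) is known to drift towards aurones when the chalcone carries a 6'-oxygen and a 2-oxygenated ring B, and both are present here.

The chosen cut falls to two benzene derivatives of similar size and a one-carbon gas, and the whole carbon skeleton forms in one flask. The forward step must achieve carbonylation of a hindered, electron-rich aryl iodide and six-membered rather than five-membered closure.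

**The iodine of ring A (9 from 8 from 6).** The C–I bond is cut. Electrophilic iodination of the free phenol would have to choose between the carbon ortho to OH and the carbon para to it, both activated by three oxygens. Directed ortho-metalation removes the choice: in 6 the methoxymethyl (MOM) ether has only one free ortho carbon, and the other C–H lies between two benzyl ethers, which direct more weakly. A carbamate would direct more strongly. It would, however, sit next to the phenoxide set free in the preceding oxidation and could migrate to it, and its removal needs forcing hydroxide or hydride beside an aryl iodide. The MOM group comes off with dilute acid (8 to 9). The forward step must lithiate the ring faster than the benzylic positions.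

**The oxygen pattern of ring A (6 from 5 from 3 from 2 from 1).** The O–CH3 bond of the future 8-OMe is cut, then the aryl C–O bond, which is traced to the formyl group of an aldehyde by Baeyer–Villiger oxidation. 2,4,6-Trihydroxybenzaldehyde 1 already holds the three phenolic oxygens in the right places. Its formyl carbon marks the fourth oxygen, and its hydrogen bond distinguishes the hydroxyl that becomes O1 (left free in 2, then MOM-protected in 3) from the two that become O5 and O7. The forward steps must achieve a selective double benzylation and an aryl (not hydride) migration.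

**The alkyne of ring B (17 from 16 from 14 from 13 from 11 from 10).** The C≡C bond is cut back to aldehyde 16 (one-carbon homologation), and the formyl C–C bond of 16 is cut back to arene 14. In 14 the position para to one benzyloxy and ortho to the other is the only doubly activated, unhindered site. Arene 14 comes from 2,4-dihydroxybenzaldehyde 10 by benzylation (11), Baeyer–Villiger oxidation (13) and methylation, the same formyl-to-methoxy logic as in ring A. Formylation and homologation take one step fewer than iodination, alkynylation with a silylacetylene and desilylation. The longer sequence is kept as a reserve.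

## Roads not taken

**Alternative 1: hidden symmetry and a quinone oxa-Michael closure of O1–C8a.**
- Cut and key step: both aryl groups are traced to the same 2,4-bis(benzyloxy)-5-methoxyphenyl ketone unit, joined through the methoxylated C3 in the symmetric diketone A1. (NH4)2Ce(NO3)6 would oxidise one para-dialkoxy ring to acylquinone A2. The enol oxygen would add to the quinone carbon next to the acyl group, and tautomerisation would give the 5,8-dihydroxyflavone A3. Methylation of the non-chelated 8-OH and hydrogenolysis would finish.
- Merits: one arene serves both rings, the 3-OMe is present from the start, and no C3 oxidation and no pressure equipment are needed. On step count this road is shorter than the chosen one.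
- Weak points: the oxidant must stop after one of two identical rings, and nothing in A1 makes the second ring less oxidisable than the first. It must expel a benzyl and a methyl group from an acyl-deactivated ring. Tetravalent cerium is itself a classical one-electron oxidant of 1,3-dicarbonyl enols. The acylquinone offers the enol carbon as well as the enol oxygen a place to attack.
- Comparison: against the shorter count, the chosen plan sets regiochemistry that is fixed by the substrates rather than by halting an oxidation half-way, and bond formations that all belong to known reaction classes.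

**Alternative 2: ortho-quinone methide hetero-Diels–Alder reaction, C4 oxidised last.**
- Cut and key step: C3–C4 and O1–C2 are cut with C4 at the methylene level. Heating hydroxybenzyl alcohol A4 would give quinone methide A5. Cycloaddition with the α-methoxy enamine A6 and loss of pyrrolidine would give the 4H-chromene A7, whose C4 must then be oxidised to the ketone.
- Merits: the route is metal-free and convergent, and the enamine brings in the 3-OMe, which the chosen plan must add in two extra steps.
- Weak points: A6 is the enamine of an ortho-substituted aryl ketone, hard to form and easily hydrolysed. A5 carries three donor oxygens and is a weak electrophile that can dimerise. The C4 methylene must be oxidised beside four benzylic ether CH2 groups, and 4H-chromenes of this kind tend to lose hydride to give flavylium ions rather than accept oxygen.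
- Comparison: the chosen plan delivers C4 at the ketone level directly from CO, so the hardest step of this alternative has no counterpart.

**Alternative 3: ring A by cyclobutenone ring expansion on a pyranone.**
- Cut and key step: C4a–C5 is cut and ring A is built on a finished pyranone. Thermolysis of cyclobutenone A8 would open the four-membered ring, with the methoxy group rotating outwards, to dienylketene A9. Six-electron closure onto the pyranone carbon that becomes C4a, then tautomerisation, would give A10.
- Merits: every ring A oxygen is placed by the squarate-derived ring with no regiochemical question, and the 5-OH emerges free and distinguished. In this respect it is better than the chosen plan, which relies on a directed lithiation to place iodine.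
- Weak points: it needs the fully substituted pyranone bearing ring B and the 3-OMe, metallated at its last α-carbon, so most of the difficulty of ring C is moved rather than removed. The electron-poor pyranone double bond is an untested partner in the electrocyclisation. The isopropyl ether needs a Lewis acid for removal on exactly the 5-hydroxy-8-methoxyflavone type that isomerises.
- Comparison: the chosen plan makes ring C from three simple pieces in one flask and ends with a neutral deprotection.

Key step: step 12

## Route

Remark: epoxide 22 and the propargylic alcohol of the reserve route are racemic; no stereocenter survives into 25.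

Step 1
Reactants: 1 2,4,6-trihydroxybenzaldehyde
Product: 2 2,4-bis(benzyloxy)-6-hydroxybenzaldehyde
Conditions: BnBr (2.05 equiv), K2CO3, DMF, rt
Reagents that add atoms: benzyl bromide, BrCc1ccccc1
Why: Williamson etherification; after the 4-hydroxyl and one ortho hydroxyl are alkylated, the remaining ortho hydroxyl is locked in a hydrogen bond to the aldehyde and is the least nucleophilic, so two equivalents at room temperature should stop at the bis-ether.

Step 2
Reactants: 2 2,4-bis(benzyloxy)-6-hydroxybenzaldehyde
Product: 3 2,4-bis(benzyloxy)-6-(methoxymethoxy)benzaldehyde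
Conditions: MOMCl, iPr2NEt, CH2Cl2, 0 °C → reflux
Reagents that add atoms: chloromethyl methyl ether, COCCl
Why: O-alkylation of a phenol with a reactive α-chloro ether; the MOM acetal is chosen because it survives peracid, base and butyllithium, directs ortho-lithiation and is removed by dilute acid.

Step 3
Reactants: 3 2,4-bis(benzyloxy)-6-(methoxymethoxy)benzaldehyde
Product: 5 2,4-bis(benzyloxy)-6-(methoxymethoxy)phenol, via aryl formate 4 (not isolated)
Conditions: mCPBA, CH2Cl2, 0 °C → rt; then K2CO3 (cat.), MeOH, rt
Reagents that add atoms: 3-chloroperbenzoic acid, O=C(OO)c1cccc(Cl)c1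
Why: Baeyer–Villiger oxidation of an electron-rich benzaldehyde (Dakin-type); the trialkoxyaryl group migrates in preference to hydrogen, and the formate is cleaved by methanolysis while benzyl and MOM ethers are untouched.

Step 4
Reactants: 5 2,4-bis(benzyloxy)-6-(methoxymethoxy)phenol
Product: 6 1,5-bis(benzyloxy)-2-methoxy-3-(methoxymethoxy)benzene
Conditions: MeI, K2CO3, DMF, rt
Reagents that add atoms: iodomethane, CI
Why: Williamson methylation of the only free hydroxyl; this installs the future 8-OMe.

Step 5
Reactants: 6 1,5-bis(benzyloxy)-2-methoxy-3-(methoxymethoxy)benzene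
Product: 8 1,5-bis(benzyloxy)-2-iodo-4-methoxy-3-(methoxymethoxy)benzene, via aryllithium 7 (not isolated)
Conditions: n-BuLi, TMEDA, THF, −78 → −40 °C; then I2, THF, −78 °C → rt
Reagents that add atoms: iodine, II
Why: Directed ortho-metalation followed by iodinolysis; the MOM ether chelates lithium and its only free ortho carbon is further acidified by the neighbouring benzyloxy group, whereas the other ring C–H lies between two weaker benzyl ether directors; low temperature should suppress benzylic deprotonation.

Step 6
Reactants: 8 1,5-bis(benzyloxy)-2-iodo-4-methoxy-3-(methoxymethoxy)benzene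
Product: 9 3,5-bis(benzyloxy)-2-iodo-6-methoxyphenol
Conditions: HCl (cat.), MeOH/THF, 40 °C
Reagents that add atoms: none
Why: Acid-catalysed acetal exchange transfers the methoxymethyl group to methanol; benzyl ethers, the methyl ether and the aryl iodide are stable to dilute acid at this temperature.

Step 7
Reactants: 10 2,4-dihydroxybenzaldehyde
Product: 11 2,4-bis(benzyloxy)benzaldehyde
Conditions: BnBr (2.5 equiv), K2CO3, DMF, 60 °C
Reagents that add atoms: benzyl bromide, BrCc1ccccc1
Why: Williamson etherification; with excess halide and warming the chelated 2-hydroxyl is alkylated as well as the 4-hydroxyl.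

Step 8
Reactants: 11 2,4-bis(benzyloxy)benzaldehyde
Product: 13 2,4-bis(benzyloxy)phenol, via aryl formate 12 (not isolated)
Conditions: mCPBA, CH2Cl2, 0 °C → rt; then K2CO3 (cat.), MeOH, rt
Reagents that add atoms: 3-chloroperbenzoic acid, O=C(OO)c1cccc(Cl)c1
Why: Baeyer–Villiger oxidation; ortho- and para-alkoxy groups make aryl migration much faster than hydride migration, and methanolysis frees the phenol.

Step 9
Reactants: 13 2,4-bis(benzyloxy)phenol
Product: 14 2,4-bis(benzyloxy)-1-methoxybenzene
Conditions: MeI, K2CO3, acetone, reflux
Reagents that add atoms: iodomethane, CI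
Why: Williamson methylation; this installs the future 5'-OMe.

Step 10
Reactants: 14 2,4-bis(benzyloxy)-1-methoxybenzene
Product: 16 2,4-bis(benzyloxy)-5-methoxybenzaldehyde, via iminium salt 15 (not isolated)
Conditions: POCl3, DMF, 0 → 70 °C; then H2O
Reagents that add atoms: N,N-dimethylformamide, CN(C)C=O; water, O
Why: Vilsmeier–Haack formylation; the carbon para to one benzyloxy group and ortho to the other is the only doubly activated, unhindered position (the carbon between the two benzyloxy groups is shielded, the one ortho to methoxy is meta to both), as in the formylation of 1,2,4-trialkoxybenzenes.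

Step 11
Reactants: 16 2,4-bis(benzyloxy)-5-methoxybenzaldehyde
Product: 17 1,5-bis(benzyloxy)-2-ethynyl-4-methoxybenzene
Conditions: dimethyl (1-diazo-2-oxopropyl)phosphonate, K2CO3, MeOH, rt
Reagents that add atoms: dimethyl (1-diazo-2-oxopropyl)phosphonate, CC(=O)C(=[N+]=[N-])P(=O)(OC)OC
Why: Seyferth–Gilbert homologation in the Ohira–Bestmann variant; the non-enolisable aryl aldehyde condenses with the diazophosphonate anion, and loss of phosphate and nitrogen followed by a 1,2-hydrogen shift gives the terminal alkyne under conditions that leave the aryl ethers alone.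

Step 12
Reactants: 9 3,5-bis(benzyloxy)-2-iodo-6-methoxyphenol; 17 1,5-bis(benzyloxy)-2-ethynyl-4-methoxybenzene; 18 carbon monoxide
Product: 21 5,7-bis(benzyloxy)-2-[2,4-bis(benzyloxy)-5-methoxyphenyl]-8-methoxy-4H-chromen-4-one, via ynone 19 (not isolated), via enaminone 20 (not isolated)
Conditions: PdCl2(PPh3)2 (5 mol %), Et2NH, CO (20 atm), 120 °C
Reagents that add atoms: none
Why: This is the palladium-catalysed carbonylative annulation of 2-iodophenols with terminal alkynes and CO, a carbonylative Sonogashira-type coupling followed by amine-mediated ring closure. Zerovalent palladium, formed from PdCl2(PPh3)2 in the amine, inserts into the C–I bond of 9, and CO insertion gives an aroyl–palladium species that is less crowded than the di-ortho-substituted aryl–palladium. Transfer of the acetylide of 17 and reductive elimination give ynone 19, forming C4a–C4 and C4–C3. Diethylamine, present as solvent, adds to the β-carbon of 19 to give enaminone 20. The phenol oxygen then attacks the same carbon and expels the amine, a 6-endo-trig addition–elimination that forms O1–C2 and closes ring C. The selectivity needed is six-membered against five-membered closure, and it is secured because in 20 only the nitrogen-bearing carbon is electrophilic, which shuts the 5-exo path to an aurone. High CO pressure is meant to make CO insertion outrun direct alkynylation of the aryl–palladium, which would end in a 2-arylbenzofuran. No stereocenter is formed, and benzyl and methyl ethers are inert to the conditions.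

Step 13
Reactants: 21 5,7-bis(benzyloxy)-2-[2,4-bis(benzyloxy)-5-methoxyphenyl]-8-methoxy-4H-chromen-4-one
Product: 23 5,7-bis(benzyloxy)-2-[2,4-bis(benzyloxy)-5-methoxyphenyl]-3-hydroxy-8-methoxy-4H-chromen-4-one, via epoxide 22 (not isolated)
Conditions: DMDO, acetone/CH2Cl2, 0 °C → rt; then p-TsOH·H2O (cat.), CH2Cl2, rt
Reagents that add atoms: dimethyldioxirane, CC1(C)OO1
Why: Dioxirane epoxidation of the enol-ether-like C2=C3 bond, then acid-catalysed opening at C2 (cation stabilised by O1 and the aryl group) and loss of the C3 proton; this is the established flavone-to-flavonol conversion and runs under neutral, anhydrous oxidation conditions that benzyl ethers tolerate.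

Step 14
Reactants: 23 5,7-bis(benzyloxy)-2-[2,4-bis(benzyloxy)-5-methoxyphenyl]-3-hydroxy-8-methoxy-4H-chromen-4-one
Product: 24 5,7-bis(benzyloxy)-2-[2,4-bis(benzyloxy)-5-methoxyphenyl]-3,8-dimethoxy-4H-chromen-4-one
Conditions: MeI, K2CO3, acetone, reflux
Reagents that add atoms: iodomethane, CI
Why: Williamson methylation of the acidic 3-hydroxyl, the only free hydroxyl in the molecule.

Step 15
Reactants: 24 5,7-bis(benzyloxy)-2-[2,4-bis(benzyloxy)-5-methoxyphenyl]-3,8-dimethoxy-4H-chromen-4-one
Product: 25 2-(2,4-dihydroxy-5-methoxyphenyl)-5,7-dihydroxy-3,8-dimethoxy-4H-chromen-4-one (5,7,2',4'-tetrahydroxy-3,8,5'-trimethoxyflavone)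
Conditions: H2 (1 atm), Pd/C (10 %), EtOAc/MeOH, rt
Reagents that add atoms: none
Why: Catalytic hydrogenolysis of four aryl benzyl ethers; the neutral conditions leave the methyl ethers and the tetrasubstituted chromone double bond and give no opportunity for Wessely–Moser isomerisation of ring A.

## Compound list

1 | 2,4,6-trihydroxybenzaldehyde | O=Cc1c(O)cc(O)cc1O | starting material
2 | 2,4-bis(benzyloxy)-6-hydroxybenzaldehyde | O=Cc1c(O)cc(OCc2ccccc2)cc1OCc1ccccc1 | intermediate
3 | 2,4-bis(benzyloxy)-6-(methoxymethoxy)benzaldehyde | COCOc1cc(OCc2ccccc2)cc(OCc2ccccc2)c1C=O | intermediate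
4 | 2,4-bis(benzyloxy)-6-(methoxymethoxy)phenyl formate | COCOc1cc(OCc2ccccc2)cc(OCc2ccccc2)c1OC=O | intermediate
5 | 2,4-bis(benzyloxy)-6-(methoxymethoxy)phenol | COCOc1cc(OCc2ccccc2)cc(OCc2ccccc2)c1O | intermediate
6 | 1,5-bis(benzyloxy)-2-methoxy-3-(methoxymethoxy)benzene | COCOc1cc(OCc2ccccc2)cc(OCc2ccccc2)c1OC | intermediate
7 | [4,6-bis(benzyloxy)-3-methoxy-2-(methoxymethoxy)phenyl]lithium | [Li]c1c(OCOC)c(OC)c(OCc2ccccc2)cc1OCc1ccccc1 | intermediate
8 | 1,5-bis(benzyloxy)-2-iodo-4-methoxy-3-(methoxymethoxy)benzene | COCOc1c(I)c(OCc2ccccc2)cc(OCc2ccccc2)c1OC | intermediate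
9 | 3,5-bis(benzyloxy)-2-iodo-6-methoxyphenol | COc1c(O)c(I)c(OCc2ccccc2)cc1OCc1ccccc1 | intermediate
10 | 2,4-dihydroxybenzaldehyde | O=Cc1ccc(O)cc1O | starting material
11 | 2,4-bis(benzyloxy)benzaldehyde | O=Cc1ccc(OCc2ccccc2)cc1OCc1ccccc1 | intermediate
12 | 2,4-bis(benzyloxy)phenyl formate | O=COc1ccc(OCc2ccccc2)cc1OCc1ccccc1 | intermediate
13 | 2,4-bis(benzyloxy)phenol | Oc1ccc(OCc2ccccc2)cc1OCc1ccccc1 | intermediate
14 | 2,4-bis(benzyloxy)-1-methoxybenzene | COc1ccc(OCc2ccccc2)cc1OCc1ccccc1 | intermediate
15 | N-[2,4-bis(benzyloxy)-5-methoxybenzylidene]-N-methylmethanaminium chloride | COc1cc(C=[N+](C)C)c(OCc2ccccc2)cc1OCc1ccccc1.[Cl-] | intermediate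
16 | 2,4-bis(benzyloxy)-5-methoxybenzaldehyde | COc1cc(C=O)c(OCc2ccccc2)cc1OCc1ccccc1 | intermediate
17 | 1,5-bis(benzyloxy)-2-ethynyl-4-methoxybenzene | C#Cc1cc(OC)c(OCc2ccccc2)cc1OCc1ccccc1 | intermediate
18 | carbon monoxide | [C-]#[O+] | starting material
19 | 1-[4,6-bis(benzyloxy)-2-hydroxy-3-methoxyphenyl]-3-[2,4-bis(benzyloxy)-5-methoxyphenyl]prop-2-yn-1-one | O=C(C#Cc1cc(OC)c(OCc2ccccc2)cc1OCc1ccccc1)c1c(O)c(OC)c(OCc2ccccc2)cc1OCc1ccccc1 | intermediate
20 | (E)-1-[4,6-bis(benzyloxy)-2-hydroxy-3-methoxyphenyl]-3-[2,4-bis(benzyloxy)-5-methoxyphenyl]-3-(diethylamino)prop-2-en-1-one (E expected; the geometry is without consequence) | CCN(CC)/C(=C/C(=O)c1c(O)c(OC)c(OCc2ccccc2)cc1OCc1ccccc1)c1cc(OC)c(OCc2ccccc2)cc1OCc1ccccc1 | intermediate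
21 | 5,7-bis(benzyloxy)-2-[2,4-bis(benzyloxy)-5-methoxyphenyl]-8-methoxy-4H-chromen-4-one | COc1cc(-c2cc(=O)c3c(OCc4ccccc4)cc(OCc4ccccc4)c(OC)c3o2)c(OCc2ccccc2)cc1OCc1ccccc1 | intermediate
22 | 4,6-bis(benzyloxy)-1a-[2,4-bis(benzyloxy)-5-methoxyphenyl]-3-methoxy-1a,7a-dihydro-7H-oxireno[2,3-b]chromen-7-one (2,3-epoxide of 21; racemic, cis ring fusion, one enantiomer drawn) | COc1cc([C@@]23O[C@@H]2C(=O)c2c(OCc4ccccc4)cc(OCc4ccccc4)c(OC)c2O3)c(OCc2ccccc2)cc1OCc1ccccc1 | intermediate
23 | 5,7-bis(benzyloxy)-2-[2,4-bis(benzyloxy)-5-methoxyphenyl]-3-hydroxy-8-methoxy-4H-chromen-4-one | COc1cc(-c2oc3c(OC)c(OCc4ccccc4)cc(OCc4ccccc4)c3c(=O)c2O)c(OCc2ccccc2)cc1OCc1ccccc1 | intermediate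
24 | 5,7-bis(benzyloxy)-2-[2,4-bis(benzyloxy)-5-methoxyphenyl]-3,8-dimethoxy-4H-chromen-4-one | COc1cc(-c2oc3c(OC)c(OCc4ccccc4)cc(OCc4ccccc4)c3c(=O)c2OC)c(OCc2ccccc2)cc1OCc1ccccc1 | intermediate
25 | 2-(2,4-dihydroxy-5-methoxyphenyl)-5,7-dihydroxy-3,8-dimethoxy-4H-chromen-4-one | COc1cc(-c2oc3c(OC)c(O)cc(O)c3c(=O)c2OC)c(O)cc1O | target

## Step count and risks

Total: 15 steps. Longest linear sequence: 10 steps (steps 1–6, then 12–15); the ring B branch (steps 7–11) joins at step 12.

**Step 12 (key step).** Oxidative addition into the electron-rich, di-ortho-substituted C–I bond may be slow. Alkynylation may then occur without CO uptake and be followed by five-membered closure. The aroyl–palladium species may also be captured by diethylamine instead of the acetylide. Fallback without palladium or CO, setting out from 6 and 17: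
- Aryllithium 7, made from 6 as in step 5, is quenched with DMF instead of iodine to give 4,6-bis(benzyloxy)-3-methoxy-2-(methoxymethoxy)benzaldehyde F1.
- Alkyne 17 is deprotonated with n-BuLi in THF at −78 °C to {[2,4-bis(benzyloxy)-5-methoxyphenyl]ethynyl}lithium F2, which adds to F1 to give the racemic propargylic alcohol 1-[4,6-bis(benzyloxy)-3-methoxy-2-(methoxymethoxy)phenyl]-3-[2,4-bis(benzyloxy)-5-methoxyphenyl]prop-2-yn-1-ol F3.
- MnO2 in CH2Cl2 oxidises F3 to 1-[4,6-bis(benzyloxy)-3-methoxy-2-(methoxymethoxy)phenyl]-3-[2,4-bis(benzyloxy)-5-methoxyphenyl]prop-2-yn-1-one F4.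
- Dilute HCl in MeOH removes the MOM group. The route is rejoined at ynone 19, which is closed with Et2NH in EtOH through 20 to 21. Steps 5 and 6 are then not needed.

**Step 5.** Lithiation may take place at the carbon between the two benzyloxy groups, or at a benzylic CH2 with subsequent Wittig rearrangement. Fallback by electrophilic substitution, setting out from 2:
- Iodination with N-iodosuccinimide in MeCN, expected ortho to the chelated hydroxyl, gives 4,6-bis(benzyloxy)-2-hydroxy-3-iodobenzaldehyde F5.
- MOMCl with NaH in DMF gives 4,6-bis(benzyloxy)-3-iodo-2-(methoxymethoxy)benzaldehyde F6.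
- Baeyer–Villiger oxidation with mCPBA gives 4,6-bis(benzyloxy)-3-iodo-2-(methoxymethoxy)phenyl formate F7, and methanolysis gives 4,6-bis(benzyloxy)-3-iodo-2-(methoxymethoxy)phenol F8.
- Methylation (MeI, K2CO3) returns to the route at 8.

**Step 13.** Epoxidation of the twisted, carbonyl-conjugated double bond may be slow enough for oxidation of benzylic C–H bonds or of the electron-rich rings to compete, and acid opening of the epoxide may be diverted to ring contraction. Fallback by deprotonation, setting out from 21:
- LiN(iPr)2 in THF at −78 °C gives {5,7-bis(benzyloxy)-2-[2,4-bis(benzyloxy)-5-methoxyphenyl]-8-methoxy-4-oxo-4H-chromen-3-yl}lithium F9.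
- B(OMe)3 traps it as dimethyl {5,7-bis(benzyloxy)-2-[2,4-bis(benzyloxy)-5-methoxyphenyl]-8-methoxy-4-oxo-4H-chromen-3-yl}boronate F10.
- Oxidation with H2O2 in AcOH in the same flask returns to the route at 23.

**Step 1.** Alkylation may not discriminate cleanly between the hydroxyls, giving mixtures of mono-, bis- and tris-ethers with some C-benzylation. Fallback, setting out from 1:
- Exhaustive benzylation (excess BnBr, K2CO3, DMF, 80 °C) gives 2,4,6-tris(benzyloxy)benzaldehyde F11.
- Chelation-controlled removal of one ortho benzyl group with MgBr2·OEt2 in toluene/Et2O at reflux returns to the route at 2.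

**Step 10.** Partial loss of benzyl groups under hot POCl3, or incomplete conversion, is possible, and the homologation of the very electron-rich aldehyde in step 11 may be sluggish. Fallback, setting out from 14 and bypassing steps 10 and 11:
- Iodination with N-iodosuccinimide in MeCN gives 1,5-bis(benzyloxy)-2-iodo-4-methoxybenzene F12.
- Sonogashira coupling with trimethylsilylacetylene (PdCl2(PPh3)2, CuI, Et3N) gives {[2,4-bis(benzyloxy)-5-methoxyphenyl]ethynyl}trimethylsilane F13.
- K2CO3 in MeOH returns to the route at 17.

## Further compounds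

F1 | step 12 | 4,6-bis(benzyloxy)-3-methoxy-2-(methoxymethoxy)benzaldehyde | COCOc1c(OC)c(OCc2ccccc2)cc(OCc2ccccc2)c1C=O
F2 | step 12 | {[2,4-bis(benzyloxy)-5-methoxyphenyl]ethynyl}lithium | [Li]C#Cc1cc(OC)c(OCc2ccccc2)cc1OCc1ccccc1
F3 | step 12 | 1-[4,6-bis(benzyloxy)-3-methoxy-2-(methoxymethoxy)phenyl]-3-[2,4-bis(benzyloxy)-5-methoxyphenyl]prop-2-yn-1-ol (racemic) | COCOc1c(OC)c(OCc2ccccc2)cc(OCc2ccccc2)c1C(O)C#Cc1cc(OC)c(OCc2ccccc2)cc1OCc1ccccc1
F4 | step 12 | 1-[4,6-bis(benzyloxy)-3-methoxy-2-(methoxymethoxy)phenyl]-3-[2,4-bis(benzyloxy)-5-methoxyphenyl]prop-2-yn-1-one | COCOc1c(OC)c(OCc2ccccc2)cc(OCc2ccccc2)c1C(=O)C#Cc1cc(OC)c(OCc2ccccc2)cc1OCc1ccccc1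
F5 | step 5 | 4,6-bis(benzyloxy)-2-hydroxy-3-iodobenzaldehyde | O=Cc1c(O)c(I)c(OCc2ccccc2)cc1OCc1ccccc1
F6 | step 5 | 4,6-bis(benzyloxy)-3-iodo-2-(methoxymethoxy)benzaldehyde | COCOc1c(I)c(OCc2ccccc2)cc(OCc2ccccc2)c1C=O
F7 | step 5 | 4,6-bis(benzyloxy)-3-iodo-2-(methoxymethoxy)phenyl formate | COCOc1c(I)c(OCc2ccccc2)cc(OCc2ccccc2)c1OC=O
F8 | step 5 | 4,6-bis(benzyloxy)-3-iodo-2-(methoxymethoxy)phenol | COCOc1c(I)c(OCc2ccccc2)cc(OCc2ccccc2)c1O
F9 | step 13 | {5,7-bis(benzyloxy)-2-[2,4-bis(benzyloxy)-5-methoxyphenyl]-8-methoxy-4-oxo-4H-chromen-3-yl}lithium | [Li]c1c(-c2cc(OC)c(OCc3ccccc3)cc2OCc2ccccc2)oc2c(OC)c(OCc3ccccc3)cc(OCc3ccccc3)c2c1=O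
F10 | step 13 | dimethyl {5,7-bis(benzyloxy)-2-[2,4-bis(benzyloxy)-5-methoxyphenyl]-8-methoxy-4-oxo-4H-chromen-3-yl}boronate | COB(OC)c1c(-c2cc(OC)c(OCc3ccccc3)cc2OCc2ccccc2)oc2c(OC)c(OCc3ccccc3)cc(OCc3ccccc3)c2c1=O
F11 | step 1 | 2,4,6-tris(benzyloxy)benzaldehyde | O=Cc1c(OCc2ccccc2)cc(OCc2ccccc2)cc1OCc1ccccc1
F12 | step 10 | 1,5-bis(benzyloxy)-2-iodo-4-methoxybenzene | COc1cc(I)c(OCc2ccccc2)cc1OCc1ccccc1
F13 | step 10 | {[2,4-bis(benzyloxy)-5-methoxyphenyl]ethynyl}trimethylsilane | COc1cc(C#C[Si](C)(C)C)c(OCc2ccccc2)cc1OCc1ccccc1
A1 | alternative 1 | 1,3-bis[2,4-bis(benzyloxy)-5-methoxyphenyl]-2-methoxypropane-1,3-dione | COC(C(=O)c1cc(OC)c(OCc2ccccc2)cc1OCc1ccccc1)C(=O)c1cc(OC)c(OCc2ccccc2)cc1OCc1ccccc1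
A2 | alternative 1 | 2-(benzyloxy)-5-{3-[2,4-bis(benzyloxy)-5-methoxyphenyl]-2-methoxy-3-oxopropanoyl}cyclohexa-2,5-diene-1,4-dione | COC(C(=O)C1=CC(=O)C(OCc2ccccc2)=CC1=O)C(=O)c1cc(OC)c(OCc2ccccc2)cc1OCc1ccccc1
A3 | alternative 1 | 7-(benzyloxy)-2-[2,4-bis(benzyloxy)-5-methoxyphenyl]-5,8-dihydroxy-3-methoxy-4H-chromen-4-one | COc1cc(-c2oc3c(O)c(OCc4ccccc4)cc(O)c3c(=O)c2OC)c(OCc2ccccc2)cc1OCc1ccccc1
A4 | alternative 2 | 3,5-bis(benzyloxy)-2-(hydroxymethyl)-6-methoxyphenol | COc1c(O)c(CO)c(OCc2ccccc2)cc1OCc1ccccc1
A5 | alternative 2 | 3,5-bis(benzyloxy)-2-methoxy-6-methylidenecyclohexa-2,4-dien-1-one | C=C1C(=O)C(OC)=C(OCc2ccccc2)C=C1OCc1ccccc1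
A6 | alternative 2 | 1-{1-[2,4-bis(benzyloxy)-5-methoxyphenyl]-2-methoxyethenyl}pyrrolidine | COC=C(N1CCCC1)c1cc(OC)c(OCc2ccccc2)cc1OCc1ccccc1
A7 | alternative 2 | 5,7-bis(benzyloxy)-2-[2,4-bis(benzyloxy)-5-methoxyphenyl]-3,8-dimethoxy-4H-chromene | COC1=C(c2cc(OC)c(OCc3ccccc3)cc2OCc2ccccc2)Oc2c(OC)c(OCc3ccccc3)cc(OCc3ccccc3)c2C1
A8 | alternative 3 | 4-{6-[2,4-bis(benzyloxy)-5-methoxyphenyl]-5-methoxy-4-oxo-4H-pyran-2-yl}-3-isopropoxy-4-methoxycyclobut-2-en-1-one (racemic) | COC1(C(OC(C)C)=CC1=O)c1cc(=O)c(OC)c(-c2cc(OC)c(OCc3ccccc3)cc2OCc2ccccc2)o1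
A9 | alternative 3 | (3Z)-4-{6-[2,4-bis(benzyloxy)-5-methoxyphenyl]-5-methoxy-4-oxo-4H-pyran-2-yl}-3-isopropoxy-4-methoxybuta-1,3-dien-1-one | O=C=C/C(OC(C)C)=C(/OC)c1cc(=O)c(OC)c(-c2cc(OC)c(OCc3ccccc3)cc2OCc2ccccc2)o1
A10 | alternative 3 | 2-[2,4-bis(benzyloxy)-5-methoxyphenyl]-5-hydroxy-7-isopropoxy-3,8-dimethoxy-4H-chromen-4-one | COc1cc(-c2oc3c(OC)c(OC(C)C)cc(O)c3c(=O)c2OC)c(OCc2ccccc2)cc1OCc1ccccc1
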